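**Strategy.** Ring A, the cyclohexenone C1(=O)–C2=C3(Me)–C4–C5–C11 (longipinane numbering; C4, C5, C10 and C11 form the cyclobutane), is disconnected by removing C2, which leads back to a bicyclo[2.1.1]hexan-2-one and a one-carbon Saegusa ring expansion. The key step opens a siloxycyclopropane with FeCl3, inserts C2 between C1 and C3 and, after loss of HCl, gives the enone with its C3 methyl in one operation. It exploits that C11 is a cyclobutane bridgehead, so the ketone enolizes only toward C3, and that C3 gives a tertiary radical. The precursor, a tricyclic five-membered ketone, comes from an intramolecular keteniminium–diene [2+2] cycloaddition and a rhodium hydroacylation.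

Key step: step 13

Remarks.
- Numbering: atoms carry the longipinane numbers of the target throughout: C1 (ketone), C2, C3 (methyl C12), C4, C5, C6 (methyl C14, oxymethylene C15), C7 (oxygenated CH), C8, C9, C10 (methyl C13), C11. Ring A = C1–C2–C3–C4–C5–C11; ring B = cyclobutane C4–C5–C11–C10; ring C = C5–C6–C7–C8–C9–C10–C11.
- Assumption: the (R)-ligand of the iridium catalyst in step 2 is taken to give (5S,6S)-5; if the sense of induction is the reverse, the (S)-ligand is used.
- Assumption: the anti selectivity of step 2 is taken to mean the C7 hydroxyl anti to C15 in the zigzag sense. This C7 configuration is opposite to the target; it is used to steer step 7 and is corrected in steps 15 and 16.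
- Compounds 3 and 5–9 are mixtures of epimers at the amide α-carbon (future C10); both converge in step 7, where this carbon becomes sp2.

**Step 1**
Reactants: 1 rac-3-methyltetrahydro-2H-pyran-2-one; 2 pyrrolidine
Product: 3 rac-5-hydroxy-2-methyl-1-(pyrrolidin-1-yl)pentan-1-one
Conditions: pyrrolidine (3 equiv), neat, 60 °C
Reagents that add atoms: none
Why: Aminolysis of the δ-lactone gives a tertiary hydroxy amide that cannot relactonize under the later basic conditions and is the direct precursor of the keteniminium ion of step 7.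

**Step 2**
Reactants: 3 rac-5-hydroxy-2-methyl-1-(pyrrolidin-1-yl)pentan-1-one; 4 rac-2-methyl-2-vinyloxirane
Product: 5 (5S,6S)-5-hydroxy-6-(hydroxymethyl)-2,6-dimethyl-1-(pyrrolidin-1-yl)oct-7-en-1-one
Conditions: Ir(η3-C3H5)[(R)-Tol-BINAP][4-cyano-3-nitrobenzoate-κC,O] (5 mol %), K3PO4 (5 mol %), THF, 45 °C
Reagents that add atoms: none
Why: Krische transfer-hydrogenative tert-(hydroxy)prenylation: the alcohol is dehydrogenated to the aldehyde, isoprene oxide is opened to a σ-allyliridium, and a closed chair transition state with the CH2OH arm pseudo-equatorial sets the quaternary C6 (ligand control) and the C7 carbinol (anti to C15) in one C–C coupling.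

**Step 3**
Reactants: 5 (5S,6S)-diol amide
Product: 6 4-[(4S,5S)-2,2-di-tert-butyl-5-methyl-5-vinyl-1,3,2-dioxasilinan-4-yl]-2-methyl-1-(pyrrolidin-1-yl)butan-1-one
Conditions: tBu2Si(OTf)2, 2,6-lutidine, CH2Cl2, 0 °C
Reagents that add atoms: di-tert-butylsilyl bis(trifluoromethanesulfonate), CC(C)(C)[Si](OS(=O)(=O)C(F)(F)F)(OS(=O)(=O)C(F)(F)F)C(C)(C)C
Why: Silylene formation ties O7 and O15 into a six-membered ring that should survive the later acidic, basic and organometallic steps and fixes the conformation used for stereocontrol in step 7.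

**Step 4**
Reactants: 6 vinyl silylene amide
Product: 7 the corresponding 5-formyl dioxasilinane (C5 aldehyde, configuration unchanged)
Conditions: O3, CH2Cl2–MeOH, −78 °C; then Me2S
Reagents that add atoms: ozone, [O-][O+]=O
Why: Ozonolysis with reductive work-up cleaves the only alkene to a neopentyl aldehyde that cannot epimerize because C6 is quaternary.

**Step 5**
Reactants: 7 aldehyde
Product: 8 the corresponding 5-[(E)-2-iodovinyl] dioxasilinane
Conditions: CHI3, CrCl2, THF, 0 °C to rt
Reagents that add atoms: iodoform, IC(I)I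
Why: Takai olefination converts the aldehyde into the vinyl iodide with the high E selectivity typical of the geminal dichromium reagent.

**Step 6**
Reactants: 8 (E)-vinyl iodide
Product: 9 the corresponding 5-[(E)-buta-1,3-dienyl] dioxasilinane (C5=C4–C3=C12 diene)
Conditions: tributyl(vinyl)stannane, Pd(PPh3)4 (5 mol %), CuI (10 mol %), DMF, 50 °C
Reagents that add atoms: tributyl(vinyl)stannane, C=C[Sn](CCCC)(CCCC)CCCC
Why: Stille coupling with retention of alkene geometry gives the (E)-1,3-diene whose inner carbon becomes C4 and whose vinyl end becomes C3 and C12.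

**Step 7**
Reactants: 9 (E)-diene amide
Product: 12 bicyclo[4.1.1]octan-8-one (rings B and C; C11 ketone; C4 vinyl trans to C6), via keteniminium triflate 10 (not isolated), via cyclobutaniminium triflate 11 (not isolated)
Conditions: Tf2O, 2,4,6-collidine, ClCH2CH2Cl (0.005 M), −20 °C to 80 °C; then aq. NaHCO3, rt
Reagents that add atoms: water, O
Why: Ghosez keteniminium–alkene [2+2] cycloaddition in the bridged mode: the iminium carbon C11 bonds to the diene terminus C5 and the enamine carbon C10 closes onto the allyl cation at C4, ring C forming through a chair-like transition state with O7 and the C14 methyl pseudo-equatorial and C15 pseudo-axial so that C4 adds anti to C15, while the E alkene places the vinyl group trans to C6.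

**Step 8**
Reactants: 12 cyclobutanone
Product: 13 C11 methoxymethylene derivative (methyl enol ether, E/Z mixture)
Conditions: Ph3P(CH2OMe)Cl, KN(SiMe3)2, THF, 0 °C to rt
Reagents that add atoms: (methoxymethyl)triphenylphosphonium chloride, COC[P+](c1ccccc1)(c1ccccc1)c1ccccc1.[Cl-]
Why: Wittig olefination of the strained, electrophilic cyclobutanone adds the carbon that becomes C1; C5 and C10 cannot epimerize.

**Step 9**
Reactants: 13 enol ether
Product: 14 C11 carbaldehyde (formyl group cis to the C4 vinyl group, both on the face of ring B away from ring C)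
Conditions: 2 M aq. HCl, THF, 0 °C to rt
Reagents that add atoms: water, O
Why: Enol ether hydrolysis: C11 is protonated from the open outer face because the inner face is blocked by the C4 vinyl group, and the resulting cis aldehyde should also be the less crowded epimer since it avoids eclipsing C6 and C9.

**Step 10**
Reactants: 14 aldehyde
Product: 15 tricyclic 3-methylbicyclo[2.1.1]hexan-2-one (C1 ketone, C3 methyl C12 syn to C5–H)
Conditions: [Rh(Ph2PCH2CH2PPh2)]ClO4 (5 mol %), CH2Cl2, 25–40 °C
Reagents that add atoms: none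
Why: Intramolecular hydroacylation by cationic monovalent rhodium: C–H oxidative addition, Markovnikov hydride insertion into the vinyl group to a six-membered acyl rhodacycle and reductive elimination close the five-membered ketone C11–C1(=O)–C3–C4 and turn C12 into the C3 methyl.

**Step 11**
Reactants: 15 tricyclic ketone
Product: 16 C1 trimethylsilyl enol ether (C1=C3)
Conditions: Me3SiOTf, Et3N, CH2Cl2, 0 °C
Reagents that add atoms: trimethylsilyl trifluoromethanesulfonate, C[Si](C)(C)OS(=O)(=O)C(F)(F)F
Why: Soft enolization can occur only toward C3 because C11 is a bridgehead, so the tetrasubstituted silyl enol ether should form regiospecifically.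

**Step 12**
Reactants: 16 silyl enol ether
Product: 17 siloxycyclopropane (C2 methylene bridging C1 and C3, syn to C5–H)
Conditions: Et2Zn, CH2I2, CH2Cl2, 0 °C to rt; pyridine quench
Reagents that add atoms: diiodomethane, ICI
Why: Furukawa–Simmons–Smith cyclopropanation of the electron-rich strained enol ether from the face anti to the C13 methyl installs the future C2.

**Step 13**
Reactants: 17 siloxycyclopropane
Product: 19 (7S)-7,15-O-(di-tert-butylsilylene)-7,15-dihydroxylongipin-2-en-1-one, via chloro ketone 18 (not isolated)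
Conditions: FeCl3 (2.5 equiv), DMF, 0 °C to rt; then NaOAc, MeOH, reflux
Reagents that add atoms: none
Why: FeCl3 oxidizes the siloxycyclopropane 17 by one electron; the strained zero-atom bridge C1–C3, shared by the cyclopropane and the five-membered ring (C1, C3, C4, C5, C11), breaks with loss of the silyl group to give the C1 ketone and a tertiary C3 radical that now lies in six-membered ring A, and chlorine transfer from a second FeCl3 gives the β-chloro ketone 18. NaOAc then removes HCl by E1cB elimination through the C2 enolate, the only enolate possible because C11 is a bridgehead, which gives the conjugated C2=C3 enone. The closest known reaction is the Ito–Saegusa one-carbon ring expansion of 1-siloxybicyclo[n.1.0]alkanes to 2-cycloalkenones. No ring is closed by bond formation: ring A arises by expansion of the five-membered ring through scission of the cyclopropane bond, the inserted atom being C2. No lasting stereocentre is created (C3 becomes sp2 and the chloride of 18 is lost), and C4, C5, C10 and C11 cannot epimerize. The step needs cleavage of the internal rather than an external cyclopropane bond and fast chlorine capture of the C3 radical; the tertiary nature of that radical, the relief of bicyclo[2.1.1]hexane strain and the excess of FeCl3 should secure this.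

**Step 14**
Reactants: 19 enone silylene
Product: 20 (4R,5S,6S,7S,10R,11R)-7,15-dihydroxylongipin-2-en-1-one (7-epi diol)
Conditions: HF·pyridine, THF–pyridine, 0 °C to rt
Reagents that add atoms: none
Why: Fluoride cleaves both Si–O bonds of the silylene without touching the enone.

**Step 15**
Reactants: 20 7-epi diol
Product: 21 1,7-dioxolongipin-2-en-15-al (keto aldehyde)
Conditions: Dess–Martin periodinane (3 equiv), NaHCO3, CH2Cl2, 0 °C to rt
Reagents that add atoms: none
Why: Dess–Martin oxidation of both hydroxyls gives a β-keto aldehyde that cannot enolize at the quaternary C6 and erases the C7 centre after it has served in step 7.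

**Step 16**
Reactants: 21 keto aldehyde
Product: 23 (4R,5S,6S,7R,10R,11R)-7,15-dihydroxylongipin-2-en-1-one, via hydroxy dione 22 (not isolated)
Conditions: Me4NBH(OAc)3 (8 equiv), MeCN–AcOH (1:1), −20 °C to rt
Reagents that add atoms: none
Why: Triacetoxyborohydride reduces the aldehyde first, and the C15 alkoxyborohydride then delivers hydride to the C7 ketone from the C15 face (Evans–Saksena directed reduction), so the new C7 hydroxyl should be trans to C15 and cis to the C14 methyl while the enone is left intact.

**Step 17**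
Reactants: 23 diol; 24 angelic acid
Product: 26 (4R,5S,6S,7R,10R,11R)-7,15-bis[(Z)-2-methylbut-2-enoyloxy]longipin-2-en-1-one (CNP0240716.2), via mixed anhydride 25 (not isolated)
Conditions: 24 (4 equiv), 2,4,6-trichlorobenzoyl chloride, Et3N, toluene, rt; then 23, toluene, 80 °C
Reagents that add atoms: none
Why: Yamaguchi-type acylation with the preformed mixed anhydride should esterify the primary and the hindered secondary hydroxyl without a nucleophilic catalyst, conditions under which the Z geometry of angelates is retained.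

**Compound list**

1 | rac-3-methyltetrahydro-2H-pyran-2-one | CC1CCCOC1=O | starting material
2 | pyrrolidine | C1CCNC1 | starting material
3 | rac-5-hydroxy-2-methyl-1-(pyrrolidin-1-yl)pentan-1-one | CC(CCCO)C(=O)N1CCCC1 | intermediate
4 | rac-2-methyl-2-vinyloxirane (isoprene oxide) | CC1(C=C)CO1 | starting material
5 | (5S,6S)-5-hydroxy-6-(hydroxymethyl)-2,6-dimethyl-1-(pyrrolidin-1-yl)oct-7-en-1-one (C2 epimers) | OC[C@](C)(C=C)[C@@H](O)CCC(C)C(=O)N1CCCC1 | intermediate
6 | 4-[(4S,5S)-2,2-di-tert-butyl-5-methyl-5-vinyl-1,3,2-dioxasilinan-4-yl]-2-methyl-1-(pyrrolidin-1-yl)butan-1-one | CC(C)(C)[Si]2(C(C)(C)C)OC[C@](C)(C=C)[C@H](CCC(C)C(=O)N1CCCC1)O2 | intermediate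
7 | 5-formyl analogue of 6 (aldehyde at the quaternary carbon) | CC(C)(C)[Si]2(C(C)(C)C)OC[C@](C)(C=O)[C@H](CCC(C)C(=O)N1CCCC1)O2 | intermediate
8 | 5-[(E)-2-iodovinyl] analogue of 6 | CC(C)(C)[Si]2(C(C)(C)C)OC[C@](C)(/C=C/I)[C@H](CCC(C)C(=O)N1CCCC1)O2 | intermediate
9 | 5-[(E)-buta-1,3-dienyl] analogue of 6 (diene amide) | CC(C)(C)[Si]2(C(C)(C)C)OC[C@](C)(/C=C/C=C)[C@H](CCC(C)C(=O)N1CCCC1)O2 | intermediate
10 | keteniminium triflate of 9 | CC(C)(C)[Si]2(C(C)(C)C)OC[C@](C)(/C=C/C=C)[C@H](CCC(C)=C=[N+]1CCCC1)O2.[O-]S(=O)(=O)C(F)(F)F | intermediate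
11 | cyclobutaniminium triflate (rings B and C closed, C11=N+) | CC(C)(C)[Si]4(C(C)(C)C)OC[C@]1(C)[C@@H]2C(=[N+]5CCCC5)[C@](C)(CC[C@@H]1O4)[C@H]2C=C.[O-]S(=O)(=O)C(F)(F)F | intermediate
12 | bicyclo[4.1.1]octan-8-one: C11 ketone, C4 vinyl trans to C6, C13 methyl on C10, O7,O15-di-tert-butylsilylene | CC(C)(C)[Si]4(C(C)(C)C)OC[C@]1(C)[C@@H]2C(=O)[C@](C)(CC[C@@H]1O4)[C@H]2C=C | intermediate
13 | C11 methoxymethylene derivative of 12 (E/Z mixture) | CC(C)(C)[Si]4(C(C)(C)C)OC[C@]1(C)[C@@H]2C(=COC)[C@](C)(CC[C@@H]1O4)[C@H]2C=C | intermediate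
14 | C11 carbaldehyde, formyl cis to the C4 vinyl group | CC(C)(C)[Si]4(C(C)(C)C)OC[C@]1(C)[C@@H]2[C@@H](C=O)[C@](C)(CC[C@@H]1O4)[C@H]2C=C | intermediate
15 | tricyclic 3-methylbicyclo[2.1.1]hexan-2-one (C1 ketone, C3–H, C12 methyl syn to C5–H) | CC(C)(C)[Si]4(C(C)(C)C)OC[C@]1(C)[C@@H]2[C@H]3C(=O)[C@@H](C)[C@@H]2[C@@]3(C)CC[C@@H]1O4 | intermediate
16 | trimethylsilyl enol ether of 15 (C1=C3) | CC(C)(C)[Si]4(C(C)(C)C)OC[C@]1(C)[C@@H]2[C@H]3C(O[Si](C)(C)C)=C(C)[C@@H]2[C@@]3(C)CC[C@@H]1O4 | intermediate
17 | siloxycyclopropane (C1–C2–C3 three-membered ring on the five-membered ring) | CC(C)(C)[Si]4(C(C)(C)C)OC[C@]1(C)[C@@H]2[C@H]3[C@@]5(O[Si](C)(C)C)C[C@@]5(C)[C@@H]2[C@@]3(C)CC[C@@H]1O4 | intermediate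
18 | 3-chloro-3-methyl ketone with ring A formed (β-chloro ketone) | CC(C)(C)[Si]4(C(C)(C)C)OC[C@]1(C)[C@@H]2[C@H]3C(=O)C[C@@](C)(Cl)[C@@H]2[C@@]3(C)CC[C@@H]1O4 | intermediate
19 | (7S)-7,15-O-(di-tert-butylsilylene)-7,15-dihydroxylongipin-2-en-1-one | CC(C)(C)[Si]4(C(C)(C)C)OC[C@]1(C)[C@@H]2[C@H]3C(=O)C=C(C)[C@@H]2[C@@]3(C)CC[C@@H]1O4 | intermediate
20 | (4R,5S,6S,7S,10R,11R)-7,15-dihydroxylongipin-2-en-1-one | OC[C@]1(C)[C@@H]2[C@H]3C(=O)C=C(C)[C@@H]2[C@@]3(C)CC[C@@H]1O | intermediate
21 | 1,7-dioxolongipin-2-en-15-al | O=C[C@]1(C)[C@@H]2[C@H]3C(=O)C=C(C)[C@@H]2[C@@]3(C)CCC1=O | intermediate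
22 | 15-hydroxylongipin-2-ene-1,7-dione (as its C15 borate in the flask) | OC[C@]1(C)[C@@H]2[C@H]3C(=O)C=C(C)[C@@H]2[C@@]3(C)CCC1=O | intermediate
23 | (4R,5S,6S,7R,10R,11R)-7,15-dihydroxylongipin-2-en-1-one | OC[C@]1(C)[C@@H]2[C@H]3C(=O)C=C(C)[C@@H]2[C@@]3(C)CC[C@H]1O | intermediate
24 | angelic acid, (Z)-2-methylbut-2-enoic acid | C/C=C(/C)C(O)=O | starting material
25 | angelic 2,4,6-trichlorobenzoic anhydride | C/C=C(/C)C(=O)OC(=O)c1c(Cl)cc(Cl)cc1Cl | intermediate
26 | (4R,5S,6S,7R,10R,11R)-7,15-bis(angeloyloxy)longipin-2-en-1-one (CNP0240716.2) | C/C=C(/C)C(=O)OC[C@]1(C)[C@@H]2[C@H]3C(=O)C=C(C)[C@@H]2[C@@]3(C)CC[C@H]1OC(=O)/C(C)=C\C | target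

**Step count.** Total: 17 steps. Longest linear sequence: 17 steps (from 1).

**Steps most likely to fail**

1. Step 7. Closure of the seven-membered ring by the keteniminium ion may be slower than oligomerization, or the facial selectivity at C5 may be poor. The fallback replaces the cationic stepwise cycloaddition by a neutral, concerted ketene cycloaddition of the Snider kind. It sets out from 9: reduction of the amide with LiNH2BH3 in THF should give the primary alcohol F1; oxidation with TEMPO and PhI(OAc)2 in MeCN–H2O should give the carboxylic acid F2; (COCl)2 with catalytic DMF should give the acid chloride F3; slow addition of F3 to Et3N in refluxing toluene at high dilution should generate the methyl ketene F4, which should add to the diene in the same bridged sense and return to the route at 12.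

2. Step 10. Decarbonylation of the acyl rhodium hydride, or alkene isomerization, may outrun the strained ring closure. The fallback is a radical closure. It sets out from 14: SmI2 with HMPA and t-BuOH in THF should form the C1 ketyl radical, which should close 5-exo onto the vinyl group and, after reduction and protonation of the primary radical to the C12 methyl, give the secondary alcohol F5; Dess–Martin oxidation of F5 should return to the route at 15.

3. Step 13. The C3 radical is a cyclobutylcarbinyl radical and may open ring B by β-scission of C4–C10 before chlorine is transferred, or an external cyclopropane bond may be cleaved to a ring-retained α,α-dimethyl ketone. The fallback avoids radicals by a two-electron electrocyclic ring expansion. It sets out from 16: CHBr3 and KOtBu in pentane at −20 °C should give the dibromocyclopropane F6; heating in toluene with pyridine should open the C1–C3 bond in a cyclopropyl-to-allyl manner with loss of Me3SiBr and give the 2-bromo enone F7; hydrodebromination with Bu3SnH and Pd(PPh3)4 (zerovalent palladium) should return to the route at 19.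

**Further compounds**

F1 | step 7 | primary alcohol from reduction of amide 9 | CC(C)(C)[Si]2(C(C)(C)C)OC[C@](C)(/C=C/C=C)[C@H](CCC(C)CO)O2
F2 | step 7 | carboxylic acid | CC(C)(C)[Si]2(C(C)(C)C)OC[C@](C)(/C=C/C=C)[C@H](CCC(C)C(O)=O)O2
F3 | step 7 | acid chloride | CC(C)(C)[Si]2(C(C)(C)C)OC[C@](C)(/C=C/C=C)[C@H](CCC(C)C(Cl)=O)O2
F4 | step 7 | methyl ketene | CC(C)(C)[Si]2(C(C)(C)C)OC[C@](C)(/C=C/C=C)[C@H](CCC(C)=C=O)O2
F5 | step 10 | C1 alcohol of 15 (hydroxyl syn to C5–H) | CC(C)(C)[Si]4(C(C)(C)C)OC[C@]1(C)[C@@H]2[C@H]3[C@@H](O)[C@@H](C)[C@@H]2[C@@]3(C)CC[C@@H]1O4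
F6 | step 13 | 2,2-dibromo siloxycyclopropane | CC(C)(C)[Si]4(C(C)(C)C)OC[C@]1(C)[C@@H]2[C@H]3[C@@]5(O[Si](C)(C)C)C(Br)(Br)[C@@]5(C)[C@@H]2[C@@]3(C)CC[C@@H]1O4
F7 | step 13 | 2-bromo analogue of enone 19 | CC(C)(C)[Si]4(C(C)(C)C)OC[C@]1(C)[C@@H]2[C@H]3C(=O)C(Br)=C(C)[C@@H]2[C@@]3(C)CC[C@@H]1O4
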